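**Plan**
1. Retrosynthetic cuts: first the two phenolic MOM acetals. The E,E-diene is then traced back by a proton shift to the skipped allene C2–C1′H=C2′=C3′H–C4′H2, and the C3 carbinol to a C3 ketone.
2. Enabling feature: in the oxolane ring, C2 is bonded to ring oxygen O1, to the oxidisable C3 and to diene carbon C1′, and it lies trans to the C5 methyl. Cutting O1–C2 and C2–C1′ together opens the ring to an acyclic α-diazoketone whose ether oxygen carries C1′–C4′ as a but-3-yn-2-yl group.
3. Further cuts: C2–C3 (acid plus CH2N2), O2–C3 of the isocoumarin (lactonisation of an alkynylbenzoic acid), C4–C4a (Sonogashira) and C3′–C4′ (allenylstannane onto an ynal-derived oxocarbenium ion, which also builds the hindered ether).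
4. Forward order: the aryl bromide (steps 1–4) and the diynyl ether (steps 5–7) are joined in step 8. The pyranone ring of the isocoumarin closes first (step 10) and the oxolane ring second (step 13). Reduction, allene-to-diene shift, geometry correction and deprotection follow.
5. Stereochemistry: C5 comes from ethyl (S)-3-hydroxybutanoate. C2 follows from C5 in the suprafacial [2,3] shift, and C3 follows from C2 by hydride attack anti to the side chain. The diene geometry is set thermodynamically.

Key step: step 13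

Remark: C1′ is the side-chain carbon on oxolane C2 and C4′ the one on isocoumarin C3. The propargylic ether carbon (made in step 7) and the allene axis (made in step 13) are carried as mixtures, because steps 13 and 15 erase them.

**Step 1**
Reactants: 1 1-bromo-3,5-dimethoxybenzene
Product: 3 2-bromo-4,6-dimethoxybenzaldehyde, via aryl iminium chloride 2 (not isolated)
Conditions: POCl3, DMF, 0 → 90 °C; then ice-water
Reagents that add atoms: N,N-dimethylformamide, CN(C)C=O; water, O
Why: Vilsmeier–Haack formylation attacks the ring position that is ortho to one methoxy group and para to the other, and avoids the crowded site between the two methoxy groups.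

**Step 2**
Reactants: 3 2-bromo-4,6-dimethoxybenzaldehyde
Product: 4 2-bromo-3-chloro-4,6-dimethoxybenzaldehyde
Conditions: SO2Cl2 (1.05 equiv), CH2Cl2, 0 °C → rt
Reagents that add atoms: sulfuryl chloride, O=S(=O)(Cl)Cl
Why: Electrophilic aromatic chlorination should go to C3, para to the 6-methoxy and ortho to the 4-methoxy group, because C5 is shielded by two flanking methoxy groups, as is usual for 6-substituted 2,4-dimethoxybenzoyl compounds.

**Step 3**
Reactants: 4 2-bromo-3-chloro-4,6-dimethoxybenzaldehyde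
Product: 5 2-bromo-3-chloro-4,6-dihydroxybenzaldehyde
Conditions: BBr3 (4 equiv), CH2Cl2, −78 °C → rt; then H2O
Reagents that add atoms: none
Why: Lewis-acid cleavage of aryl methyl ethers removes both methyl groups at a stage where only the aldehyde and two aryl halides, all inert to BBr3, are present.

**Step 4**
Reactants: 5 2-bromo-3-chloro-4,6-dihydroxybenzaldehyde
Product: 6 2-bromo-3-chloro-4,6-bis(methoxymethoxy)benzaldehyde
Conditions: NaH, MOMCl, DMF, 0 °C → rt
Reagents that add atoms: chloromethyl methyl ether, COCCl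
Why: Williamson-type O-alkylation of the bis-phenoxide also covers the hydrogen-bonded 6-OH and installs acetals that survive base, fluoride, hydride and carbenoid chemistry and leave under mild acid.

**Step 5**
Reactants: 7 ethyl (S)-3-hydroxybutanoate
Product: 8 2-(trimethylsilyl)ethyl (S)-3-hydroxybutanoate
Conditions: Me3SiCH2CH2OH (3 equiv), Ti(OEt)4 (10 mol %), toluene, 95 °C, EtOH distilled off
Reagents that add atoms: 2-(trimethylsilyl)ethanol, C[Si](C)(C)CCO
Why: Titanate-mediated transesterification exchanges the ester group of β-hydroxy esters without elimination or loss of configuration, and gives an ester that fluoride can later cleave beside the base-sensitive isocoumarin lactone.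

**Step 6**
Reactants: 8 2-(trimethylsilyl)ethyl (S)-3-hydroxybutanoate
Product: 9 2-(trimethylsilyl)ethyl (S)-3-(trimethylsilyloxy)butanoate
Conditions: Me3SiCl, Et3N, CH2Cl2, 0 °C
Reagents that add atoms: chlorotrimethylsilane, C[Si](C)(C)Cl
Why: Routine O-silylation turns the alcohol into the alkoxysilane needed for aprotic acetal formation and does not touch the stereocentre.

**Step 7**
Reactants: 9 2-(trimethylsilyl)ethyl (S)-3-(trimethylsilyloxy)butanoate (2.1 equiv); 10 3-(trimethylsilyl)propynal; 11 tributyl(propa-1,2-dienyl)stannane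
Product: 13 2-(trimethylsilyl)ethyl (3S)-3-{[1-(trimethylsilyl)hexa-1,5-diyn-3-yl]oxy}butanoate (both epimers at the diynyl carbon), via symmetrical ynal acetal 12 (not isolated)
Conditions: 9, 10, Me3SiOTf (5 mol %), CH2Cl2, −78 °C; then 11 (1.3 equiv), Me3SiOTf (1.1 equiv), −78 → −40 °C
Reagents that add atoms: none
Why: Silyl-triflate-catalysed acetalisation of the non-enolisable ynal with the alkoxysilane, followed by Hosomi–Sakurai-type SE2′ substitution of one alkoxy group by the allenylstannane, builds the secondary–secondary ether by C–C bond formation on an oxocarbenium ion that has no β-hydrogen to lose, and the new centre needs no control because step 13 deletes it.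

**Step 8**
Reactants: 6 2-bromo-3-chloro-4,6-bis(methoxymethoxy)benzaldehyde; 13 2-(trimethylsilyl)ethyl (3S)-3-{[1-(trimethylsilyl)hexa-1,5-diyn-3-yl]oxy}butanoate
Product: 14 2-(trimethylsilyl)ethyl (3S)-3-({6-[2-chloro-6-formyl-3,5-bis(methoxymethoxy)phenyl]-1-(trimethylsilyl)hexa-1,5-diyn-3-yl}oxy)butanoate
Conditions: PdCl2(PPh3)2 (5 mol %), CuI (10 mol %), Et3N, DMF (degassed), 70 °C
Reagents that add atoms: none
Why: Sonogashira coupling engages only the free alkyne terminus and the C–Br bond, which the ortho formyl group activates over C–Cl, and the tertiary amine rules out aldehyde–alkyne–amine condensation.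

**Step 9**
Reactants: 14 the alkynyl benzaldehyde of step 8
Product: 15 3-chloro-4,6-bis(methoxymethoxy)-2-[4-({(2S)-4-oxo-4-[2-(trimethylsilyl)ethoxy]butan-2-yl}oxy)-6-(trimethylsilyl)hexa-1,5-diyn-1-yl]benzoic acid
Conditions: NaClO2, NaH2PO4, 2-methyl-2-butene (excess), t-BuOH–H2O, rt
Reagents that add atoms: sodium chlorite, [Na+].[O-]Cl=O
Why: Pinnick oxidation converts the hindered aldehyde into the acid under buffered conditions that spare alkynes, MOM acetals and silyl groups, while the alkene scavenger keeps hypochlorous acid away from the electron-rich ring.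

**Step 10**
Reactants: 15 the alkynyl benzoic acid of step 9
Product: 16 2-(trimethylsilyl)ethyl (3S)-3-({1-[5-chloro-6,8-bis(methoxymethoxy)-1-oxo-1H-isochromen-3-yl]-4-(trimethylsilyl)but-3-yn-2-yl}oxy)butanoate
Conditions: Ph3PAuNTf2 (3 mol %), CH2Cl2, rt
Reagents that add atoms: none
Why: Gold-catalysed 6-endo-dig cycloisomerisation lets the ortho carboxyl group attack the alkyl-bearing alkyne carbon, which the carbonyl-substituted arene polarises as the electrophilic end under base-free conditions, while the silyl-capped alkyne is too hindered to compete.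

**Step 11**
Reactants: 16 the isocoumarin silyl ester of step 10
Product: 17 (3S)-3-({1-[5-chloro-6,8-bis(methoxymethoxy)-1-oxo-1H-isochromen-3-yl]but-3-yn-2-yl}oxy)butanoic acid
Conditions: n-Bu4NF (3.5 equiv), THF, 0 °C → rt; cold 0.5 M HCl wash
Reagents that add atoms: none
Why: Fluoride-induced fragmentation of the 2-(trimethylsilyl)ethyl ester and C-desilylation of the alkyne take place in one operation and avoid the hydroxide that would open the enol lactone to a β-alkoxy ketone prone to elimination.

**Step 12**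
Reactants: 17 the alkynyl ether acid of step 11
Product: 19 (4S)-1-diazo-4-({1-[5-chloro-6,8-bis(methoxymethoxy)-1-oxo-1H-isochromen-3-yl]but-3-yn-2-yl}oxy)pentan-2-one, via isobutyl carbonic anhydride 18 (not isolated)
Conditions: i-BuOCOCl, Et3N, THF, −20 °C; then CH2N2 (excess), Et2O, 0 °C → rt
Reagents that add atoms: diazomethane, C=[N+]=[N-]; isobutyl chloroformate, CC(C)COC(=O)Cl (retained only in 18)
Why: Acylation of diazomethane by a mixed carbonic anhydride, the first stage of the Arndt–Eistert sequence, is the standard mild route from β-alkoxy acids to α-diazoketones, and no free phenol or activated alkene is present to consume the reagent.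

**Step 13**
Reactants: 19 the diazoketone of step 12
Product: 21 (2S,5S)-2-{4-[5-chloro-6,8-bis(methoxymethoxy)-1-oxo-1H-isochromen-3-yl]buta-1,2-dien-1-yl}-5-methyloxolan-3-one (allene axis as a mixture), via oxonium ylide 20 (not isolated)
Conditions: Cu(acac)2 (10 mol %), THF, reflux, slow addition of 19 (final ca. 0.01 M)
Reagents that add atoms: none
Why: Cu(acac)2 expels N2 from 19, and a lone pair of the ether oxygen five atoms away captures the electrophilic copper carbenoid carbon, which forms O1–C2 and closes the oxolan-3-one ring (five-membered closure, exo with respect to the Cu=C bond) as ylide 20. The ylide then undergoes a concerted suprafacial [2,3]-sigmatropic shift through a five-membered envelope transition state in which the terminal alkyne carbon bonds to C2 while the O–CH bond breaks, so the but-3-yn-2-yl group arrives as a 1,3-disubstituted allene that already holds C1′–C4′. The closest known reaction type is the copper- or rhodium-catalysed oxonium ylide formation and [2,3] rearrangement of allyl and propargyl ethers of β-alkoxy diazoketones, which gives 2,5-trans oxolan-3-ones. C2 is set as S by the resident C5 centre, because the migrating group sits on oxygen anti to the C5 methyl and is delivered to the same face of C2, hence trans to the methyl, and both propargylic epimers converge on this configuration. The step needs ylide formation to outrun C–H insertion and alkyne cyclopropenation, and the [2,3] shift to outrun the [1,2] shift and proton transfer from the CH2 beside the isocoumarin. The 1,5-relationship of oxygen and carbenoid carbon, the unhindered alkyne terminus and the preference of acetylacetonate-ligated copper carbenoids for heteroatom lone pairs favour this outcome, and high dilution suppresses carbene dimerisation.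

**Step 14**
Reactants: 21 the allenyl ketone of step 13 (used at once after filtration through a short neutral pad)
Product: 22 5-chloro-3-{4-[(2S,3S,5S)-3-hydroxy-5-methyloxolan-2-yl]buta-2,3-dien-1-yl}-6,8-bis(methoxymethoxy)-1H-isochromen-1-one
Conditions: LiBH(s-Bu)3, THF, −78 °C; then AcOH
Reagents that add atoms: none
Why: Diastereoselective ketone reduction with a hindered trialkylborohydride delivers hydride to the face opposite the adjacent C2 side chain, which places the C3 hydroxyl cis to that chain (3S), removes the acidity of C2–H before any base is used, and is fast enough at −78 °C to leave the lactone alone.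

**Step 15**
Reactants: 22 the allenyl alcohol of step 14
Product: 23 5-chloro-3-{(1E)-4-[(2S,3S,5S)-3-hydroxy-5-methyloxolan-2-yl]buta-1,3-dien-1-yl}-6,8-bis(methoxymethoxy)-1H-isochromen-1-one (C1′=C2′ geometry mixed)
Conditions: DBU (1.5 equiv), MeCN, rt → 50 °C
Reagents that add atoms: none
Why: In this base-mediated prototropic allene-to-diene isomerisation the amidine removes a proton from C4′H2, which is activated by both the allene and the lactone-conjugated C3=C4 bond, and reprotonation at the central allene carbon gives the fully conjugated diene with C3′=C4′ formed E, while C1′=C2′ is expected Z-rich because the proton arrives from the side away from the oxolane.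

**Step 16**
Reactants: 23 the diene mixture of step 15
Product: 24 5-chloro-3-{(1E,3E)-4-[(2S,3S,5S)-3-hydroxy-5-methyloxolan-2-yl]buta-1,3-dien-1-yl}-6,8-bis(methoxymethoxy)-1H-isochromen-1-one
Conditions: I2 (5 mol %), CH2Cl2, visible light, rt
Reagents that add atoms: none
Why: Iodine-catalysed photoisomerisation adds iodine atoms reversibly to the aryl-conjugated diene, allows bond rotation and funnels the mixture to the more stable all-E isomer without touching the sp3 stereocentres or the still-protected arene.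

**Step 17**
Reactants: 24 the protected E,E-diene of step 16
Product: 25 5-chloro-6,8-dihydroxy-3-{(1E,3E)-4-[(2S,3S,5S)-3-hydroxy-5-methyloxolan-2-yl]buta-1,3-dien-1-yl}-1H-isochromen-1-one
Conditions: HCl (1.25 M in MeOH), CH2Cl2, 0 °C → rt
Reagents that add atoms: none
Why: Acid-catalysed acetal exchange with methanol removes phenolic MOM groups, the peri 8-O-acetal fastest, under conditions mild enough that the dienylic C2–O1 bond, which the neighbouring hydroxyl and the electron-poor heteroarene deactivate, should not ionise.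

**Compound list**
1 | 1-bromo-3,5-dimethoxybenzene | COc1cc(OC)cc(Br)c1 | starting material
2 | [(2-bromo-4,6-dimethoxyphenyl)methylidene]dimethylammonium chloride | COc1cc(Br)c(C=[N+](C)C)c(OC)c1.[Cl-] | intermediate
3 | 2-bromo-4,6-dimethoxybenzaldehyde | COc1cc(Br)c(C=O)c(OC)c1 | intermediate
4 | 2-bromo-3-chloro-4,6-dimethoxybenzaldehyde | COc1cc(OC)c(C=O)c(Br)c1Cl | intermediate
5 | 2-bromo-3-chloro-4,6-dihydroxybenzaldehyde | Oc1cc(O)c(C=O)c(Br)c1Cl | intermediate
6 | 2-bromo-3-chloro-4,6-bis(methoxymethoxy)benzaldehyde | COCOc1cc(OCOC)c(C=O)c(Br)c1Cl | intermediate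
7 | ethyl (S)-3-hydroxybutanoate | C[C@H](O)CC(=O)OCC | starting material
8 | 2-(trimethylsilyl)ethyl (S)-3-hydroxybutanoate | C[C@H](O)CC(=O)OCC[Si](C)(C)C | intermediate
9 | 2-(trimethylsilyl)ethyl (S)-3-(trimethylsilyloxy)butanoate | C[C@H](O[Si](C)(C)C)CC(=O)OCC[Si](C)(C)C | intermediate
10 | 3-(trimethylsilyl)propynal | C[Si](C)(C)C#CC=O | starting material
11 | tributyl(propa-1,2-dienyl)stannane | CCCC[Sn](CCCC)(CCCC)C=C=C | starting material
12 | bis[2-(trimethylsilyl)ethyl] (3S,3′S)-3,3′-{[3-(trimethylsilyl)prop-2-yne-1,1-diyl]bis(oxy)}dibutanoate | C[C@H](OC(C#C[Si](C)(C)C)O[C@@H](C)CC(=O)OCC[Si](C)(C)C)CC(=O)OCC[Si](C)(C)C | intermediate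
13 | 2-(trimethylsilyl)ethyl (3S)-3-{[1-(trimethylsilyl)hexa-1,5-diyn-3-yl]oxy}butanoate | C[C@H](OC(CC#C)C#C[Si](C)(C)C)CC(=O)OCC[Si](C)(C)C | intermediate
14 | 2-(trimethylsilyl)ethyl (3S)-3-({6-[2-chloro-6-formyl-3,5-bis(methoxymethoxy)phenyl]-1-(trimethylsilyl)hexa-1,5-diyn-3-yl}oxy)butanoate | C[C@H](OC(CC#Cc1c(Cl)c(OCOC)cc(OCOC)c1C=O)C#C[Si](C)(C)C)CC(=O)OCC[Si](C)(C)C | intermediate
15 | 3-chloro-4,6-bis(methoxymethoxy)-2-[4-({(2S)-4-oxo-4-[2-(trimethylsilyl)ethoxy]butan-2-yl}oxy)-6-(trimethylsilyl)hexa-1,5-diyn-1-yl]benzoic acid | C[C@H](OC(CC#Cc1c(Cl)c(OCOC)cc(OCOC)c1C(=O)O)C#C[Si](C)(C)C)CC(=O)OCC[Si](C)(C)C | intermediate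
16 | 2-(trimethylsilyl)ethyl (3S)-3-({1-[5-chloro-6,8-bis(methoxymethoxy)-1-oxo-1H-isochromen-3-yl]-4-(trimethylsilyl)but-3-yn-2-yl}oxy)butanoate | C[C@H](OC(Cc1cc2c(Cl)c(OCOC)cc(OCOC)c2c(=O)o1)C#C[Si](C)(C)C)CC(=O)OCC[Si](C)(C)C | intermediate
17 | (3S)-3-({1-[5-chloro-6,8-bis(methoxymethoxy)-1-oxo-1H-isochromen-3-yl]but-3-yn-2-yl}oxy)butanoic acid | C[C@H](OC(C#C)Cc1cc2c(Cl)c(OCOC)cc(OCOC)c2c(=O)o1)CC(=O)O | intermediate
18 | mixed anhydride of 17 with isobutyl hydrogen carbonate | C[C@H](OC(C#C)Cc1cc2c(Cl)c(OCOC)cc(OCOC)c2c(=O)o1)CC(=O)OC(=O)OCC(C)C | intermediate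
19 | (4S)-1-diazo-4-({1-[5-chloro-6,8-bis(methoxymethoxy)-1-oxo-1H-isochromen-3-yl]but-3-yn-2-yl}oxy)pentan-2-one | C[C@H](OC(C#C)Cc1cc2c(Cl)c(OCOC)cc(OCOC)c2c(=O)o1)CC(=O)C=[N+]=[N-] | intermediate
20 | (5S)-1-{1-[5-chloro-6,8-bis(methoxymethoxy)-1-oxo-1H-isochromen-3-yl]but-3-yn-2-yl}-5-methyl-3-oxooxolan-1-ium-2-ide | C[C@H]1CC(=O)[CH-][O+]1C(C#C)Cc3cc4c(Cl)c(OCOC)cc(OCOC)c4c(=O)o3 | intermediate
21 | (2S,5S)-2-{4-[5-chloro-6,8-bis(methoxymethoxy)-1-oxo-1H-isochromen-3-yl]buta-1,2-dien-1-yl}-5-methyloxolan-3-one | C[C@H]1CC(=O)[C@H](C=C=CCc2cc3c(Cl)c(OCOC)cc(OCOC)c3c(=O)o2)O1 | intermediate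
22 | 5-chloro-3-{4-[(2S,3S,5S)-3-hydroxy-5-methyloxolan-2-yl]buta-2,3-dien-1-yl}-6,8-bis(methoxymethoxy)-1H-isochromen-1-one | C[C@H]1C[C@H](O)[C@H](C=C=CCc2cc3c(Cl)c(OCOC)cc(OCOC)c3c(=O)o2)O1 | intermediate
23 | 5-chloro-3-{(1E)-4-[(2S,3S,5S)-3-hydroxy-5-methyloxolan-2-yl]buta-1,3-dien-1-yl}-6,8-bis(methoxymethoxy)-1H-isochromen-1-one, C1′=C2′ geometry mixed | C[C@H]1C[C@H](O)[C@H](C=C/C=C/c2cc3c(Cl)c(OCOC)cc(OCOC)c3c(=O)o2)O1 | intermediate
24 | 5-chloro-3-{(1E,3E)-4-[(2S,3S,5S)-3-hydroxy-5-methyloxolan-2-yl]buta-1,3-dien-1-yl}-6,8-bis(methoxymethoxy)-1H-isochromen-1-one | C[C@H]1C[C@H](O)[C@H](/C=C/C=C/c2cc3c(Cl)c(OCOC)cc(OCOC)c3c(=O)o2)O1 | intermediate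
25 | 5-chloro-6,8-dihydroxy-3-{(1E,3E)-4-[(2S,3S,5S)-3-hydroxy-5-methyloxolan-2-yl]buta-1,3-dien-1-yl}-1H-isochromen-1-one | C[C@H]1C[C@H](O)[C@H](/C=C/C=C/c2cc3c(Cl)c(O)cc(O)c3c(=O)o2)O1 | target

Total step count: 17.
Longest linear sequence: 14 steps (steps 1–4, then 8–17). The ether branch (steps 5–7) joins at step 8.

**Steps most likely to fail**

**Step 13.**
- What may go wrong: the ylide may collapse by proton transfer from the acidified CH2 beside the isocoumarin (loss of the side chain as a conjugated enyne). It may also undergo a [1,2] shift of the secondary propargylic group, or the carbenoid may be diverted by the lactone or the alkyne.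
- Fallback: build the oxolane before the isocoumarin, so that the ylide carries only a hydrocarbon side chain. This sets out from 13 and returns at 23.
- n-Bu4NF strips all silicon from 13 to give (3S)-3-(hexa-1,5-diyn-3-yloxy)butanoic acid F1.
- i-BuOCOCl and Et3N convert it into the isobutyl carbonic anhydride of that acid F2, and CH2N2 gives (4S)-1-diazo-4-(hexa-1,5-diyn-3-yloxy)pentan-2-one F3.
- Cu(acac)2 in THF at reflux leads through (5S)-1-(hexa-1,5-diyn-3-yl)-5-methyl-3-oxooxolan-1-ium-2-ide F4 to (2S,5S)-2-(hexa-1,2-dien-5-yn-1-yl)-5-methyloxolan-3-one F5.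
- LiBH(s-Bu)3 reduces this to (2S,3S,5S)-2-(hexa-1,2-dien-5-yn-1-yl)-5-methyloxolan-3-ol F6.
- Sonogashira coupling of the free alkyne with 6 gives 3-chloro-2-{6-[(2S,3S,5S)-3-hydroxy-5-methyloxolan-2-yl]hexa-4,5-dien-1-yn-1-yl}-4,6-bis(methoxymethoxy)benzaldehyde F7.
- DBU moves the allene into conjugation between oxolane and arylalkyne to give 3-chloro-2-{(3E)-6-[(2S,3S,5S)-3-hydroxy-5-methyloxolan-2-yl]hexa-3,5-dien-1-yn-1-yl}-4,6-bis(methoxymethoxy)benzaldehyde F8.
- Pinnick oxidation gives the corresponding dienynyl benzoic acid F9, and Ph3PAuNTf2 closes the pyranone ring 6-endo to 23, which re-enters the route at step 16.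

**Step 15.**
- What may go wrong: the amidine may deprotonate C4′H2 too slowly, or stronger base may attack the lactone, so that the allene is not carried cleanly into conjugation.
- Fallback: replace the carbanion pathway by hydropalladation and β-hydride elimination on an O-protected substrate. This sets out from 22 and returns at 25.
- Et3SiCl and imidazole give the triethylsilyl ether of 22 F10, which blocks attack of the hydroxyl on a π-allyl intermediate.
- Pd(PPh3)4 (5 mol %) with PhCO2H (20 mol %) in toluene at 80 °C generates a palladium hydride that adds to the central allene carbon. The equilibrating syn π-allyl complex loses the activated C4′ hydrogen to give the triethylsilyl ether of 24 F11 directly as the E,E-diene.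
- The conditions of step 17 then remove the silyl ether together with both MOM groups and deliver 25.

**Step 7.**
- What may go wrong: the electron-poor alkynyl acetal may ionise sluggishly, the stannane may add directly to unconverted aldehyde, or propargyl and allenyl transfer may scramble.
- Fallback: form the ether C–O bond on a cobalt-stabilised propargylic cation (Nicholas reaction) instead of the C–C bond. This sets out from 10 and 8 and returns at 13.
- Barbier addition of propargyl bromide and zinc to 10 gives 1-(trimethylsilyl)hexa-1,5-diyn-3-ol F12.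
- Co2(CO)8 (2.2 equiv) complexes both alkynes to give the bis(hexacarbonyldicobalt) complex of that diynol F13.
- BF3·OEt2 at −20 °C in the presence of excess 8 gives the bis(hexacarbonyldicobalt) complex of 13 F14, and (NH4)2Ce(NO3)6 in acetone at 0 °C releases 13.

**Further compounds**
F1 | step 13 | (3S)-3-(hexa-1,5-diyn-3-yloxy)butanoic acid | C[C@H](OC(CC#C)C#C)CC(=O)O
F2 | step 13 | mixed anhydride of F1 with isobutyl hydrogen carbonate | C[C@H](OC(CC#C)C#C)CC(=O)OC(=O)OCC(C)C
F3 | step 13 | (4S)-1-diazo-4-(hexa-1,5-diyn-3-yloxy)pentan-2-one | C[C@H](OC(CC#C)C#C)CC(=O)C=[N+]=[N-]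
F4 | step 13 | (5S)-1-(hexa-1,5-diyn-3-yl)-5-methyl-3-oxooxolan-1-ium-2-ide | C[C@H]1CC(=O)[CH-][O+]1C(CC#C)C#C
F5 | step 13 | (2S,5S)-2-(hexa-1,2-dien-5-yn-1-yl)-5-methyloxolan-3-one | C[C@H]1CC(=O)[C@H](C=C=CCC#C)O1
F6 | step 13 | (2S,3S,5S)-2-(hexa-1,2-dien-5-yn-1-yl)-5-methyloxolan-3-ol | C[C@H]1C[C@H](O)[C@H](C=C=CCC#C)O1
F7 | step 13 | 3-chloro-2-{6-[(2S,3S,5S)-3-hydroxy-5-methyloxolan-2-yl]hexa-4,5-dien-1-yn-1-yl}-4,6-bis(methoxymethoxy)benzaldehyde | C[C@H]1C[C@H](O)[C@H](C=C=CCC#Cc2c(Cl)c(OCOC)cc(OCOC)c2C=O)O1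
F8 | step 13 | 3-chloro-2-{(3E)-6-[(2S,3S,5S)-3-hydroxy-5-methyloxolan-2-yl]hexa-3,5-dien-1-yn-1-yl}-4,6-bis(methoxymethoxy)benzaldehyde, distal alkene geometry mixed | C[C@H]1C[C@H](O)[C@H](C=C/C=C/C#Cc2c(Cl)c(OCOC)cc(OCOC)c2C=O)O1
F9 | step 13 | 3-chloro-2-{(3E)-6-[(2S,3S,5S)-3-hydroxy-5-methyloxolan-2-yl]hexa-3,5-dien-1-yn-1-yl}-4,6-bis(methoxymethoxy)benzoic acid, distal alkene geometry mixed | C[C@H]1C[C@H](O)[C@H](C=C/C=C/C#Cc2c(Cl)c(OCOC)cc(OCOC)c2C(=O)O)O1
F10 | step 15 | 5-chloro-6,8-bis(methoxymethoxy)-3-{4-[(2S,3S,5S)-5-methyl-3-(triethylsilyloxy)oxolan-2-yl]buta-2,3-dien-1-yl}-1H-isochromen-1-one | C[C@H]1C[C@H](O[Si](CC)(CC)CC)[C@H](C=C=CCc2cc3c(Cl)c(OCOC)cc(OCOC)c3c(=O)o2)O1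
F11 | step 15 | 5-chloro-6,8-bis(methoxymethoxy)-3-{(1E,3E)-4-[(2S,3S,5S)-5-methyl-3-(triethylsilyloxy)oxolan-2-yl]buta-1,3-dien-1-yl}-1H-isochromen-1-one | C[C@H]1C[C@H](O[Si](CC)(CC)CC)[C@H](/C=C/C=C/c2cc3c(Cl)c(OCOC)cc(OCOC)c3c(=O)o2)O1
F12 | step 7 | 1-(trimethylsilyl)hexa-1,5-diyn-3-ol | C[Si](C)(C)C#CC(O)CC#C
F13 | step 7 | bis(hexacarbonyldicobalt) complex of F12, written as its components | C[Si](C)(C)C#CC(O)CC#C.[Co].[Co].[Co].[Co].[C-]#[O+].[C-]#[O+].[C-]#[O+].[C-]#[O+].[C-]#[O+].[C-]#[O+].[C-]#[O+].[C-]#[O+].[C-]#[O+].[C-]#[O+].[C-]#[O+].[C-]#[O+]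
F14 | step 7 | bis(hexacarbonyldicobalt) complex of 13, written as its components | C[C@H](OC(CC#C)C#C[Si](C)(C)C)CC(=O)OCC[Si](C)(C)C.[Co].[Co].[Co].[Co].[C-]#[O+].[C-]#[O+].[C-]#[O+].[C-]#[O+].[C-]#[O+].[C-]#[O+].[C-]#[O+].[C-]#[O+].[C-]#[O+].[C-]#[O+].[C-]#[O+].[C-]#[O+]
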